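**Strategy.** Ring B of the drimane core is read as the p-menthane of (R)-carvone: the isopropenyl carbon becomes the gem-dimethyl carbon C4, the α′-carbon becomes quaternary C10 and the carbonyl is C9. Everything rests on closing ring A between C3 and C4. Iron-hydride hydrogen-atom transfer to the isopropenyl group of a trans-dialkylated carvone gives the tertiary C4 radical, which adds 6-exo to the tosylhydrazone carbon (C3) of a 3-oxopropyl chain on C10; loss of sulfinate and N2 leaves C3 as CH2. One operation thus forges quaternary C4 and the trans-decalin and erases the activating group. The aryl unit is then joined at the C9 ketone and the sulfates are installed last.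

Key step: step 5

Remark on numbering: drimane numbering is used for the decalin (ring A = C1–C5, C10; ring B = C5–C10; C11 = benzylidene carbon); primes denote the aryl ring (C1′ bonded to C11).
Remark on the target form: the target is drawn as the free bis(hydrogen sulfate); it is assumed that cold acidification of the sulfate salt in the last step delivers this form, which is best stored as a salt.

Step 1
Reactants: 1 (R)-(−)-carvone
Product: 3 trans-6-methylcarvone (5R,6S)-2,6-dimethyl-5-(prop-1-en-2-yl)cyclohex-2-en-1-one, via lithium dienolate 2 (not isolated)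
Conditions: LiN(i-Pr)2, THF, −78 °C; MeI, −78 → 0 °C
Reagents that add atoms: iodomethane, CI
Why: Kinetic α′-deprotonation gives the cross-conjugated lithium dienolate, which is methylated (enolate alkylation); the new C6 centre is irrelevant because it is enolised again in step 2.

Step 2
Reactants: 3 trans-6-methylcarvone; 4 propargyl bromide
Product: 6 (5S,6S)-2,6-dimethyl-5-(prop-1-en-2-yl)-6-(prop-2-yn-1-yl)cyclohex-2-en-1-one, via lithium dienolate 5 (not isolated)
Conditions: LiN(i-Pr)2, THF, −78 → 0 °C; then 4, DMPU, −78 °C → rt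
Reagents that add atoms: none
Why: Second enolate alkylation, in which the electrophile should enter anti to the pseudoaxial isopropenyl group on the neighbouring carbon, so that the chain ends trans and the methyl cis to isopropenyl and the quaternary centre (future C10) is set.

Step 3
Reactants: 6 propargyl enone
Product: 7 3-[(1S,6S)-1,3-dimethyl-2-oxo-6-(prop-1-en-2-yl)cyclohex-3-en-1-yl]propanal
Conditions: CpRu(MeCN)3PF6 (5 mol %), 5,5′-bis(trifluoromethyl)-2,2′-bipyridine (5 mol %), H2O, NMP, 25 °C
Reagents that add atoms: water, O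
Why: Ruthenium-catalysed anti-Markovnikov hydration of the terminal alkyne through a vinylidene should give the aldehyde and leave both alkenes and the hindered enone untouched.

Step 4
Reactants: 7 keto aldehyde
Product: 8 (E)-N′-tosylhydrazone of aldehyde 7
Conditions: TsNHNH2 (1.0 equiv), MeOH, 0 °C → rt
Reagents that add atoms: p-toluenesulfonohydrazide, Cc1ccc(cc1)S(=O)(=O)NN
Why: Hydrazone condensation, chemoselective for the unhindered aldehyde over the α′-quaternary enone carbonyl.

Step 5
Reactants: 8 tosylhydrazone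
Product: 11 bicyclic enone (4aS,8aS)-2,5,5,8a-tetramethyl-4a,5,6,7,8,8a-hexahydronaphthalen-1(4H)-one, via cyclised N′-tosylhydrazine 9 (not isolated), via monoalkyl diazene 10 (not isolated)
Conditions: Fe(acac)3 (0.5 equiv), PhSiH3 (2.5 equiv), EtOH (0.02 M), 60 °C; then NaOAc, 80 °C
Reagents that add atoms: none
Why: An iron hydride formed from Fe(acac)3 and PhSiH3 transfers a hydrogen atom to the CH2 terminus of the isopropenyl group (Markovnikov), and the resulting tertiary C4 radical adds to the hydrazone carbon C3; the nitrogen radical is reduced to hydrazine 9, and NaOAc with heat eliminates sulfinate to diazene 10, which loses N2 and leaves C3 as CH2. The closest known reaction type is the hydrogen-atom-transfer-initiated reductive alkylation (hydromethylation) of alkenes with sulfonylhydrazones, joined to a Caglioti-type fragmentation. Ring A closes in the 6-exo-trig mode onto C=N. No new stereocentre is formed (C4 carries two methyls, C3 ends as CH2), and the trans ring fusion follows from the existing trans arrangement of the C5 substituent and the C10 chain, both equatorial in a chair-like transition state. The step needs hydrogen-atom transfer at the electron-rich 1,1-disubstituted alkene and not at the electron-poor enone C7=C8, and capture of the radical before it is reduced. This should be secured by the polarity match of a nucleophilic tertiary radical with the electrophilic C=N, by high dilution, and by the fact that attack on the enone carbon C7 would need a four-membered ring.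

Step 6
Reactants: 11 bicyclic enone
Product: 12 (2S,4aS,8aS)-2,5,5,8a-tetramethyloctahydronaphthalen-1(2H)-one (8β-methyl, axial)
Conditions: H2 (1 atm), 10% Pd/C, EtOAc, rt
Reagents that add atoms: none
Why: Heterogeneous catalytic hydrogenation should add H2 syn from the α face, anti to the axial C10 methyl, so that H-8 is α and the C8 methyl is β (axial, kinetic); neutral conditions should avoid epimerisation.

Step 7
Reactants: 13 2,4,5-trihydroxybenzaldehyde
Product: 14 2,5-dihydroxy-4-[2-(trimethylsilyl)ethoxy]benzaldehyde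
Conditions: Me3SiCH2CH2OH (1.0 equiv), PPh3, DIAD, THF, 0 °C → rt
Reagents that add atoms: 2-(trimethylsilyl)ethanol, C[Si](C)(C)CCO
Why: Mitsunobu etherification should take the most acidic phenol (4-OH, para to the formyl group), while the 2-OH is hydrogen-bonded to the aldehyde and the 5-OH is less acidic.

Step 8
Reactants: 14 mono-ether
Product: 15 2,5-bis(methoxymethoxy)-4-[2-(trimethylsilyl)ethoxy]benzaldehyde
Conditions: MOMCl, i-Pr2NEt, CH2Cl2, 0 → 40 °C
Reagents that add atoms: chloromethyl methyl ether, COCCl
Why: O-alkylation of both remaining phenols (MOM protection), giving ethers that later direct ortho-metalation.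

Step 9
Reactants: 15 aldehyde
Product: 16 {2,5-bis(methoxymethoxy)-4-[2-(trimethylsilyl)ethoxy]phenyl}methanol
Conditions: NaBH4, MeOH, 0 °C
Reagents that add atoms: none
Why: Borohydride reduction of the aryl aldehyde to the benzyl alcohol.

Step 10
Reactants: 16 benzyl alcohol
Product: 18 1-(chloromethyl)-2,5-bis(methoxymethoxy)-4-[2-(trimethylsilyl)ethoxy]benzene, via benzyl mesylate 17 (not isolated)
Conditions: MsCl, Et3N, CH2Cl2, 0 °C → rt; used at once
Reagents that add atoms: methanesulfonyl chloride, CS(=O)(=O)Cl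
Why: Mesylation followed by displacement of the activated benzylic mesylate by the chloride set free gives the chloride under base, so that the MOM ethers survive.

Step 11
Reactants: 12 axial-methyl ketone; 18 benzyl chloride
Product: 20 (1S,2S,4aS,8aS)-1-{2,5-bis(methoxymethoxy)-4-[2-(trimethylsilyl)ethoxy]benzyl}-2,5,5,8a-tetramethyldecahydronaphthalen-1-ol, via benzylmagnesium chloride 19 (not isolated)
Conditions: 18, Mg, THF, 0 °C; then 12, CeCl3, THF, −78 → 0 °C; aq. NH4Cl
Reagents that add atoms: none
Why: Grignard formation and CeCl3-mediated 1,2-addition (organocerium, weakly basic, so C8 should not be enolised); the nucleophile should attack axially from the α face because the β face is shielded by the axial methyls on C8 and C10, giving 9β-OH and 9α-benzyl.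

Step 12
Reactants: 20 tertiary alcohol
Product: 21 (1E,2S,4aS,8aS)-1-{2,5-bis(methoxymethoxy)-4-[2-(trimethylsilyl)ethoxy]benzylidene}-2,5,5,8a-tetramethyldecahydronaphthalene
Conditions: Burgess reagent (MeO2CN−SO2N+Et3), toluene, 60 °C
Reagents that add atoms: none
Why: Burgess syn-elimination: the 9β-OH has no cis hydrogen in the ring (C10 is quaternary, H-8 is α), so only a C11 hydrogen can be removed and the exocyclic alkene should form, with the aryl group turned away from quaternary C10 (E).

Step 13
Reactants: 21 styrene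
Product: 23 3-[(E)-((2S,4aS,8aS)-2,5,5,8a-tetramethyloctahydronaphthalen-1(2H)-ylidene)methyl]-2,5-bis(methoxymethoxy)-6-[2-(trimethylsilyl)ethoxy]benzaldehyde, via aryllithium 22 (not isolated)
Conditions: n-BuLi, TMEDA, THF, −20 → 0 °C; DMF, −78 °C → rt; aq. NH4Cl
Reagents that add atoms: N,N-dimethylformamide, CN(C)C=O
Why: Directed ortho-metalation at C3′, the only position flanked by two alkoxy groups (2′-OMOM and 4′-ether), followed by formylation with DMF.

Step 14
Reactants: 23 bis-MOM aldehyde
Product: 25 2,5-dihydroxy-3-[(E)-((2S,4aS,8aS)-2,5,5,8a-tetramethyloctahydronaphthalen-1(2H)-ylidene)methyl]-6-[2-(trimethylsilyl)ethoxy]benzaldehyde, via bis(trimethylsilyl) ether 24 (not isolated)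
Conditions: TMSOTf, 2,2′-bipyridyl, CH2Cl2, 0 °C → rt; then H2O; under argon
Reagents that add atoms: none
Why: Buffered silyl-triflate cleavage of the aryl MOM ethers to aryl silyl ethers that hydrolyse on work-up; the non-protic conditions should spare the silylethyl ether and avoid acid-induced addition of the 2′-OH to the alkene.

Step 15
Reactants: 25 hydroquinone
Product: 26 disodium 2′,5′-bis-sulfate of 25
Conditions: SO3·pyridine (excess), pyridine, 50 °C; then aq. NaHCO3
Reagents that add atoms: sulfur trioxide–pyridine complex, [O-]S(=O)(=O)[n+]1ccccc1; sodium hydrogen carbonate, [Na+].OC([O-])=O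
Why: O-sulfation of the two free phenols with the 4′-oxygen still blocked, which fixes the 2′,5′-pattern.

Step 16
Reactants: 26 disodium bis-sulfate
Product: 27 CNP0309628.1
Conditions: Bu4NF, THF, 40 °C; then 1 M HCl to pH 2, 0 °C, rapid isolation
Reagents that add atoms: none
Why: Fluoride-induced β-elimination of the 2-(trimethylsilyl)ethyl ether releases ethene and the 4′-phenoxide (a good leaving group ortho to the formyl group), while aryl sulfate monoester anions are inert to fluoride; cold acidification gives the acid form.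

**Compound list**

1 | (R)-(−)-carvone, (5R)-2-methyl-5-(prop-1-en-2-yl)cyclohex-2-en-1-one | CC1=CC[C@@H](C(C)=C)CC1=O | starting material
2 | lithium cross-conjugated dienolate of carvone (not isolated) | CC1=CC[C@@H](C(C)=C)C=C1O[Li] | intermediate
3 | trans-6-methylcarvone, (5R,6S)-2,6-dimethyl-5-(prop-1-en-2-yl)cyclohex-2-en-1-one (major epimer) | CC1=CC[C@@H](C(C)=C)[C@H](C)C1=O | intermediate
4 | propargyl bromide (3-bromoprop-1-yne) | C#CCBr | starting material
5 | lithium dienolate of 3 (not isolated) | CC1=CC[C@@H](C(C)=C)C(C)=C1O[Li] | intermediate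
6 | (5S,6S)-2,6-dimethyl-5-(prop-1-en-2-yl)-6-(prop-2-yn-1-yl)cyclohex-2-en-1-one | CC1=CC[C@@H](C(C)=C)[C@](C)(CC#C)C1=O | intermediate
7 | 3-[(1S,6S)-1,3-dimethyl-2-oxo-6-(prop-1-en-2-yl)cyclohex-3-en-1-yl]propanal | CC1=CC[C@@H](C(C)=C)[C@](C)(CCC=O)C1=O | intermediate
8 | (E)-N′-tosylhydrazone of 7 | CC1=CC[C@@H](C(C)=C)[C@](C)(CC/C=N/NS(=O)(=O)c2ccc(C)cc2)C1=O | intermediate
9 | cyclised N-alkyl-N′-tosylhydrazine, hydrazine on C3 of ring A, both C3 epimers (not isolated) | CC1=CC[C@H]2C(C)(C)C(NNS(=O)(=O)c3ccc(C)cc3)CC[C@]2(C)C1=O | intermediate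
10 | monoalkyl diazene on C3, both C3 epimers (not isolated) | CC1=CC[C@H]2C(C)(C)C(N=N)CC[C@]2(C)C1=O | intermediate
11 | (4aS,8aS)-2,5,5,8a-tetramethyl-4a,5,6,7,8,8a-hexahydronaphthalen-1(4H)-one | CC1=CC[C@H]2C(C)(C)CCC[C@]2(C)C1=O | intermediate
12 | (2S,4aS,8aS)-2,5,5,8a-tetramethyloctahydronaphthalen-1(2H)-one (8β-methyl) | C[C@H]1CC[C@H]2C(C)(C)CCC[C@]2(C)C1=O | intermediate
13 | 2,4,5-trihydroxybenzaldehyde | O=Cc1cc(O)c(O)cc1O | starting material
14 | 2,5-dihydroxy-4-[2-(trimethylsilyl)ethoxy]benzaldehyde | O=Cc1cc(O)c(OCC[Si](C)(C)C)cc1O | intermediate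
15 | 2,5-bis(methoxymethoxy)-4-[2-(trimethylsilyl)ethoxy]benzaldehyde | O=Cc1cc(OCOC)c(OCC[Si](C)(C)C)cc1OCOC | intermediate
16 | {2,5-bis(methoxymethoxy)-4-[2-(trimethylsilyl)ethoxy]phenyl}methanol | OCc1cc(OCOC)c(OCC[Si](C)(C)C)cc1OCOC | intermediate
17 | methanesulfonate of 16 (not isolated) | CS(=O)(=O)OCc1cc(OCOC)c(OCC[Si](C)(C)C)cc1OCOC | intermediate
18 | 1-(chloromethyl)-2,5-bis(methoxymethoxy)-4-[2-(trimethylsilyl)ethoxy]benzene | ClCc1cc(OCOC)c(OCC[Si](C)(C)C)cc1OCOC | intermediate
19 | benzylmagnesium chloride from 18 (not isolated) | Cl[Mg]Cc1cc(OCOC)c(OCC[Si](C)(C)C)cc1OCOC | intermediate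
20 | (1S,2S,4aS,8aS)-1-{2,5-bis(methoxymethoxy)-4-[2-(trimethylsilyl)ethoxy]benzyl}-2,5,5,8a-tetramethyldecahydronaphthalen-1-ol (9β-OH) | C[C@H]1CC[C@H]2C(C)(C)CCC[C@]2(C)[C@]1(O)Cc1cc(OCOC)c(OCC[Si](C)(C)C)cc1OCOC | intermediate
21 | (1E,2S,4aS,8aS)-1-{2,5-bis(methoxymethoxy)-4-[2-(trimethylsilyl)ethoxy]benzylidene}-2,5,5,8a-tetramethyldecahydronaphthalene | C[C@H]1CC[C@H]2C(C)(C)CCC[C@]2(C)/C1=C/c1cc(OCOC)c(OCC[Si](C)(C)C)cc1OCOC | intermediate
22 | 3′-aryllithium of 21 (not isolated) | C[C@H]1CC[C@H]2C(C)(C)CCC[C@]2(C)/C1=C/c1cc(OCOC)c(OCC[Si](C)(C)C)c([Li])c1OCOC | intermediate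
23 | 3′-formyl derivative of 21 | C[C@H]1CC[C@H]2C(C)(C)CCC[C@]2(C)/C1=C/c1cc(OCOC)c(OCC[Si](C)(C)C)c(C=O)c1OCOC | intermediate
24 | 2′,5′-bis(trimethylsilyl) ether (not isolated) | C[C@H]1CC[C@H]2C(C)(C)CCC[C@]2(C)/C1=C/c1cc(O[Si](C)(C)C)c(OCC[Si](C)(C)C)c(C=O)c1O[Si](C)(C)C | intermediate
25 | 2′,5′-dihydroxy-3′-formyl-4′-[2-(trimethylsilyl)ethoxy] styrene | C[C@H]1CC[C@H]2C(C)(C)CCC[C@]2(C)/C1=C/c1cc(O)c(OCC[Si](C)(C)C)c(C=O)c1O | intermediate
26 | disodium 2′,5′-bis-sulfate of 25 | C[C@H]1CC[C@H]2C(C)(C)CCC[C@]2(C)/C1=C/c1cc(OS(=O)(=O)[O-])c(OCC[Si](C)(C)C)c(C=O)c1OS(=O)(=O)[O-].[Na+].[Na+] | intermediate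
27 | CNP0309628.1, (5S,8S,10S,9E) bis(hydrogen sulfate) | C[C@H]1CC[C@H]2C(C)(C)CCC[C@]2(C)/C1=C/c1cc(OS(=O)(=O)O)c(O)c(C=O)c1OS(=O)(=O)O | target

**Total step count:** 16 (steps 1–6 and 11–16 in the terpenoid line, steps 7–10 in the aryl line).
**Longest linear sequence:** 12 steps from (R)-carvone (steps 1–6, 11–16).

**Steps most likely to fail**

1. Step 5. The C4 radical may be reduced before it is captured by the C=N bond (net hydrogenation of the isopropenyl group), hydrogen-atom transfer may reach the enone, or sulfinate loss and denitrogenation may stay incomplete. The fallback sets out from 3 and comes back at 11. Dienolate 5 is alkylated with methyl 2-(bromomethyl)acrylate to give the acrylate F1. The same Fe(acac)3/PhSiH3 hydrogen-atom transfer then closes ring A by a Giese-type 6-endo-trig addition of the C4 radical to the acrylate CH2 (a much faster radical trap), giving the ester F2. LiOH hydrolysis gives the acid F3. Hydrodecarboxylation (9-mesityl-10-methylacridinium tetrafluoroborate, PhSSPh, CF3CH2OH, 450 nm) returns enone 11.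

2. Step 11. Wurtz homocoupling may dominate during magnesium insertion into the very electron-rich benzyl chloride, and the hindered ketone may be enolised (with loss of the axial C8 configuration) instead of attacked. The fallback sets out from ketone 12 and aldehyde 15 and comes back at 20; it forms the C11–C1′ bond instead of the C9–C11 bond. Aldehyde 15 is oxidised (NaClO2, NaH2PO4, 2-methyl-2-butene) to the benzoic acid F4 and bromodecarboxylated (Bu4NBr3, K3PO4, MeCN, 100 °C) to the aryl bromide F5. Exchange with t-BuLi gives the aryllithium F6. Ketone 12 is treated with dimethylsulfonium methylide (Me3SI, n-BuLi; Corey–Chaykovsky, CH2 delivered axially from the α face) to give the spiro-epoxide F7. Opening of F7 at its CH2 terminus by F6 with CuI (10 mol %) gives 20.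

3. Step 12. The hindered tertiary sulfamate may ionise (E1), which would give endocyclic elimination or a 1,2-methyl shift from C10 in place of the syn-elimination, and E/Z control may be poor. The fallback sets out from ketone 12 (through the spiro-epoxide F7 and the aryllithium F6 described above) and comes back at 21. F7 is rearranged with BF3·OEt2 (Meinwald rearrangement) to the aldehyde F8. Addition of F6 gives the secondary benzylic alcohol F9. Its dehydration (MsCl, Et3N) through the electron-rich benzylic position can only remove H-9 and should give the E-alkene 21.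

**Further compounds**

F1 | step 5 | methyl 2-{[(1S,6S)-1,3-dimethyl-2-oxo-6-(prop-1-en-2-yl)cyclohex-3-en-1-yl]methyl}prop-2-enoate | CC1=CC[C@@H](C(C)=C)[C@](C)(CC(=C)C(=O)OC)C1=O
F2 | step 5 | methyl (4aS,8aS)-4,4,7,8a-tetramethyl-8-oxo-1,2,3,4,4a,5,8,8a-octahydronaphthalene-2-carboxylate (both C2 epimers) | CC1=CC[C@H]2C(C)(C)CC(C(=O)OC)C[C@]2(C)C1=O
F3 | step 5 | (4aS,8aS)-4,4,7,8a-tetramethyl-8-oxo-1,2,3,4,4a,5,8,8a-octahydronaphthalene-2-carboxylic acid (both C2 epimers) | CC1=CC[C@H]2C(C)(C)CC(C(=O)O)C[C@]2(C)C1=O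
F4 | step 11 | 2,5-bis(methoxymethoxy)-4-[2-(trimethylsilyl)ethoxy]benzoic acid | OC(=O)c1cc(OCOC)c(OCC[Si](C)(C)C)cc1OCOC
F5 | step 11 | 1-bromo-2,5-bis(methoxymethoxy)-4-[2-(trimethylsilyl)ethoxy]benzene | Brc1cc(OCOC)c(OCC[Si](C)(C)C)cc1OCOC
F6 | step 11 | {2,5-bis(methoxymethoxy)-4-[2-(trimethylsilyl)ethoxy]phenyl}lithium | [Li]c1cc(OCOC)c(OCC[Si](C)(C)C)cc1OCOC
F7 | step 11 | spiro-epoxide of ketone 12 at C9 (oxygen β, CH2 α) | C[C@H]1CC[C@H]2C(C)(C)CCC[C@]2(C)[C@]13CO3
F8 | step 12 | (2S,4aS,8aS)-2,5,5,8a-tetramethyldecahydronaphthalene-1-carbaldehyde (both C9 epimers) | C[C@H]1CC[C@H]2C(C)(C)CCC[C@]2(C)C1C=O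
F9 | step 12 | secondary benzylic alcohol from F8 and F6 (epimers at C9 and C11) | C[C@H]1CC[C@H]2C(C)(C)CCC[C@]2(C)C1C(O)c1cc(OCOC)c(OCC[Si](C)(C)C)cc1OCOC
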